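**Plan**

- Cuts: in the 5-hydroxyindole, C3a–C7a and C4–C5 are cut together (after water is put back across C2–C3). This opens both of its rings to an N-Boc-2-aminofuran tied to a terminal alkyne through a tertiary carbinol.
- Enabling feature: the oxygen-bearing C5 lies para to the nitrogen-bearing C7a in the benzo ring, the same 1,4-relation that the ring oxygen spans between C5 and the amino carbon C2 of a 2-aminofuran. C7a, C7, C6 and C5 are the furan carbons; C3a and C4 are the alkyne carbons.
- Earlier cuts: carbinol–ethynyl bond (acetylide addition), central ring–carbonyl bond (aryllithium plus Weinreb amide), N–CH2 bond (carbamate alkylation), and central ring–C3 bond of the 6-methoxyindole (Suzuki–Miyaura).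
- Forward: the central benzene ring and the 6-methoxyindole are bought as rings. The side chain, then the indole, then the alkyne are attached; the pyrrole and benzo rings of the second indole close in one thermal operation; the tosyl group is removed last.
- Stereochemistry: the target has no stereocentre. The single carbinol centre of the cycloaddition precursor is made racemic and disappears on aromatisation.

Key step: step 8

Remark: both aryl–indole axes have only methoxy and hydrogen ortho neighbours and are taken as freely rotating, so no atropisomerism is treated. tert-Butyl furan-2-ylcarbamate is taken as a catalogue compound.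

Step 1
Reactants: 1 1,2,4,5-tetramethoxybenzene
Product: 2 1,4-dibromo-2,3,5,6-tetramethoxybenzene
Conditions: Br2 (2.1 equiv), CH2Cl2, 0 °C to rt
Reagents that add atoms: bromine, BrBr
Why: Electrophilic aromatic bromination: the only two free positions of 1 are each flanked by two methoxy groups and strongly activated, so both should be brominated, and the low temperature holds back oxidative demethylation.

Step 2
Reactants: 3 tert-butyl furan-2-ylcarbamate; 4 2-chloro-N-methoxy-N-methylacetamide
Product: 5 tert-butyl N-(furan-2-yl)-N-{2-[methoxy(methyl)amino]-2-oxoethyl}carbamate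
Conditions: NaH, DMF, 0 °C; then 4, Bu4NI (cat.), 0 °C to rt
Reagents that add atoms: none
Why: SN2 N-alkylation of a carbamate anion: deprotonated 3 is a soft nitrogen nucleophile that should displace the halide from the activated α-carbon of 4 and leave the Weinreb carbonyl untouched.

Step 3
Reactants: 2 1,4-dibromo-2,3,5,6-tetramethoxybenzene; 5 tert-butyl N-(furan-2-yl)-N-{2-[methoxy(methyl)amino]-2-oxoethyl}carbamate
Product: 7 tert-butyl N-[2-(4-bromo-2,3,5,6-tetramethoxyphenyl)-2-oxoethyl]-N-(furan-2-yl)carbamate, via 4-bromo-2,3,5,6-tetramethoxyphenyllithium 6 (not isolated)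
Conditions: n-BuLi (1.0 equiv), THF, −78 °C; then 5, −78 to −40 °C; then aq NH4Cl
Reagents that add atoms: none
Why: Bromine–lithium exchange followed by Weinreb ketone synthesis: one equivalent of n-BuLi should exchange only one of the two equivalent bromides, since a second exchange on the already metalated ring is disfavoured, and the chelated tetrahedral adduct of 6 with 5 holds the acylation at the ketone level until the quench.

Step 4
Reactants: 8 6-methoxyindole
Product: 10 3-iodo-6-methoxy-1-tosylindole, via 3-iodo-6-methoxyindole 9 (not isolated)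
Conditions: KOH (4 equiv), I2 (1.0 equiv), DMF, 0 °C to rt; then TsCl (1.5 equiv), 0 °C to rt
Reagents that add atoms: iodine, [I][I]; p-toluenesulfonyl chloride, Cc1ccc(S(=O)(=O)Cl)cc1
Why: Electrophilic iodination at C3, the most nucleophilic position of a free indole, followed in the same flask by N-sulfonylation of the potassium indolide, which avoids handling the light- and air-sensitive 9.

Step 5
Reactants: 10 3-iodo-6-methoxy-1-tosylindole
Product: 11 6-methoxy-3-(4,4,5,5-tetramethyl-1,3,2-dioxaborolan-2-yl)-1-tosylindole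
Conditions: HBpin (1.5 equiv), Et3N, Pd(PPh3)4 (3 mol%), dioxane, 80 °C
Reagents that add atoms: pinacolborane, [H]B1OC(C)(C)C(C)(C)O1
Why: Masuda-type palladium-catalysed borylation: the C3–I bond adds oxidatively to zerovalent palladium and boron is transferred from the amine-activated pinacolborane, a reaction class well established for N-sulfonyl-3-iodoindoles.

Step 6
Reactants: 7 tert-butyl N-[2-(4-bromo-2,3,5,6-tetramethoxyphenyl)-2-oxoethyl]-N-(furan-2-yl)carbamate; 11 6-methoxy-3-(4,4,5,5-tetramethyl-1,3,2-dioxaborolan-2-yl)-1-tosylindole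
Product: 12 tert-butyl N-(furan-2-yl)-N-{2-oxo-2-[2,3,5,6-tetramethoxy-4-(6-methoxy-1-tosylindol-3-yl)phenyl]ethyl}carbamate
Conditions: Pd(OAc)2 (5 mol%), SPhos (10 mol%), K3PO4, toluene/H2O (10:1), degassed, 90 °C
Reagents that add atoms: none
Why: Suzuki–Miyaura coupling: the bulky electron-rich biarylphosphine should allow oxidative addition into the di-ortho-methoxy aryl bromide and reductive elimination of the hindered biaryl, while phosphate in an alcohol-free toluene–water mixture spares tosyl, Boc, ketone and amidofuran.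

Step 7
Reactants: 12 tert-butyl N-(furan-2-yl)-N-{2-oxo-2-[2,3,5,6-tetramethoxy-4-(6-methoxy-1-tosylindol-3-yl)phenyl]ethyl}carbamate; 13 ethynylmagnesium bromide
Product: 14 racemic tert-butyl N-(furan-2-yl)-N-{2-hydroxy-2-[2,3,5,6-tetramethoxy-4-(6-methoxy-1-tosylindol-3-yl)phenyl]but-3-yn-1-yl}carbamate
Conditions: 13 (3 equiv), LaCl3·2LiCl (30 mol%), THF, −20 to 0 °C; then aq NH4Cl at 0 °C
Reagents that add atoms: none
Why: 1,2-Addition of an alkynyl Grignard reagent to a ketone, in which the oxophilic lanthanum salt raises carbonyl electrophilicity and suppresses enolisation and the small linear nucleophile can reach the carbonyl twisted out of the plane of the di-ortho-substituted ring; the new carbinol centre forms without control as a racemate, which is harmless because step 8 removes it.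

Step 8
Reactants: 14 racemic tert-butyl N-(furan-2-yl)-N-{2-hydroxy-2-[2,3,5,6-tetramethoxy-4-(6-methoxy-1-tosylindol-3-yl)phenyl]but-3-yn-1-yl}carbamate
Product: 18 3-[2,3,5,6-tetramethoxy-4-(6-methoxy-1-tosylindol-3-yl)phenyl]-1H-indol-5-ol, via 5,7a-epoxy-bridged cycloadduct 15 (not isolated), via N-Boc-indoline-3,5-diol 16 (not isolated), via N-Boc-5-hydroxyindole 17 (not isolated)
Conditions: o-dichlorobenzene (0.02 M, degassed), sealed vial, microwave, 200 °C
Reagents that add atoms: none
Why: Thermal intramolecular Diels–Alder reaction of the furan: the electron-rich 2-amidofuran (diene, furan C2–C5) adds suprafacially across the tethered terminal alkyne, the internal alkyne carbon bonding to the nitrogen-bearing furan C2 (future C3a–C7a) and the terminal CH to furan C5 (future C4–C5), to give the 7-oxanorbornadiene 15. The carbamate nitrogen then pushes the oxygen bridge off C7a and loss of the C5 proton aromatises the six-membered ring to phenol 16, after which elimination of water between the tertiary C3–OH and C2–H gives 17 and the Boc group leaves at this temperature as 2-methylpropene and CO2. The closest known reaction type is the microwave-promoted cycloaddition–fragmentation–aromatisation cascade of N-Boc-2-aminofurans bearing tertiary alkynol tethers, which delivers 3-substituted 5-hydroxyindoles. The five-membered ring closes in the fused mode because the three-atom tether N–CH2–C(OH)Ar joins the diene terminus to the dienophile, and the six-membered ring closes as the [4+2] ring itself. No stereocentre remains in 18, since the centres of 15 and 16 (racemic) are all erased by aromatisation, so facial selectivity is irrelevant. The step needs regioselectivity, secured by the short tether, which cannot reach the opposite orientation and so places oxygen at C5; it also needs cycloaddition to outrun Boc thermolysis, which is helped by angle compression at the fully substituted carbinol carbon bearing the bulky aryl group and by the unhindered alkyne terminus, while tosylindole and methyl ethers are thermally inert spectators.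

Step 9
Reactants: 18 3-[2,3,5,6-tetramethoxy-4-(6-methoxy-1-tosylindol-3-yl)phenyl]-1H-indol-5-ol
Product: 19 3-[2,3,5,6-tetramethoxy-4-(6-methoxy-1H-indol-3-yl)phenyl]-1H-indol-5-ol (CNP0234672.0)
Conditions: Mg turnings (10 equiv), MeOH, ultrasound, rt
Reagents that add atoms: none
Why: Reductive desulfonylation by single-electron transfer from magnesium to the arenesulfonyl group, which should cleave the N–S bond of the N-tosylindole and leave the aryl methyl ethers, the phenol and both indole rings untouched.

**Compound list**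

1 | 1,2,4,5-tetramethoxybenzene | COc1cc(OC)c(OC)cc1OC | starting material
2 | 1,4-dibromo-2,3,5,6-tetramethoxybenzene | COc1c(Br)c(OC)c(OC)c(Br)c1OC | intermediate
3 | tert-butyl furan-2-ylcarbamate | CC(C)(C)OC(=O)Nc1ccco1 | starting material
4 | 2-chloro-N-methoxy-N-methylacetamide | CON(C)C(=O)CCl | starting material
5 | tert-butyl N-(furan-2-yl)-N-{2-[methoxy(methyl)amino]-2-oxoethyl}carbamate | CON(C)C(=O)CN(C(=O)OC(C)(C)C)c1ccco1 | intermediate
6 | 4-bromo-2,3,5,6-tetramethoxyphenyllithium (formed in situ) | [Li]c1c(OC)c(OC)c(Br)c(OC)c1OC | intermediate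
7 | tert-butyl N-[2-(4-bromo-2,3,5,6-tetramethoxyphenyl)-2-oxoethyl]-N-(furan-2-yl)carbamate | COc1c(Br)c(OC)c(OC)c(C(=O)CN(C(=O)OC(C)(C)C)c2ccco2)c1OC | intermediate
8 | 6-methoxyindole | COc1ccc2cc[nH]c2c1 | starting material
9 | 3-iodo-6-methoxyindole (formed in situ) | Ic1c[nH]c2cc(OC)ccc12 | intermediate
10 | 3-iodo-6-methoxy-1-tosylindole | Ic1cn(S(=O)(=O)c2ccc(C)cc2)c2cc(OC)ccc12 | intermediate
11 | 6-methoxy-3-(4,4,5,5-tetramethyl-1,3,2-dioxaborolan-2-yl)-1-tosylindole | COc1ccc2c(B3OC(C)(C)C(C)(C)O3)cn(S(=O)(=O)c3ccc(C)cc3)c2c1 | intermediate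
12 | tert-butyl N-(furan-2-yl)-N-{2-oxo-2-[2,3,5,6-tetramethoxy-4-(6-methoxy-1-tosylindol-3-yl)phenyl]ethyl}carbamate | COc1ccc2c(-c3c(OC)c(OC)c(C(=O)CN(C(=O)OC(C)(C)C)c4ccco4)c(OC)c3OC)cn(S(=O)(=O)c3ccc(C)cc3)c2c1 | intermediate
13 | ethynylmagnesium bromide | C#C[Mg]Br | starting material
14 | racemic tert-butyl N-(furan-2-yl)-N-{2-hydroxy-2-[2,3,5,6-tetramethoxy-4-(6-methoxy-1-tosylindol-3-yl)phenyl]but-3-yn-1-yl}carbamate | C#CC(O)(CN(C(=O)OC(C)(C)C)c1ccco1)c1c(OC)c(OC)c(-c2cn(S(=O)(=O)c3ccc(C)cc3)c3cc(OC)ccc23)c(OC)c1OC | intermediate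
15 | tert-butyl 3-aryl-3-hydroxy-2,3-dihydro-5H-5,7a-epoxyindole-1-carboxylate, aryl = 2,3,5,6-tetramethoxy-4-(6-methoxy-1-tosylindol-3-yl)phenyl (racemic diastereomer mixture, formed in situ) | CC(C)(C)OC(=O)N1CC(O)(c4c(OC)c(OC)c(-c5cn(S(=O)(=O)c6ccc(C)cc6)c6cc(OC)ccc56)c(OC)c4OC)C2=CC3C=CC12O3 | intermediate
16 | tert-butyl 3-aryl-3,5-dihydroxy-2,3-dihydroindole-1-carboxylate, same aryl (racemic, formed in situ) | CC(C)(C)OC(=O)N1CC(O)(c3c(OC)c(OC)c(-c4cn(S(=O)(=O)c5ccc(C)cc5)c5cc(OC)ccc45)c(OC)c3OC)c2cc(O)ccc21 | intermediate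
17 | tert-butyl 5-hydroxy-3-[2,3,5,6-tetramethoxy-4-(6-methoxy-1-tosylindol-3-yl)phenyl]indole-1-carboxylate (formed in situ) | CC(C)(C)OC(=O)n1cc(-c3c(OC)c(OC)c(-c4cn(S(=O)(=O)c5ccc(C)cc5)c5cc(OC)ccc45)c(OC)c3OC)c2cc(O)ccc21 | intermediate
18 | 3-[2,3,5,6-tetramethoxy-4-(6-methoxy-1-tosylindol-3-yl)phenyl]-1H-indol-5-ol | COc1ccc2c(-c3c(OC)c(OC)c(-c4c[nH]c5ccc(O)cc45)c(OC)c3OC)cn(S(=O)(=O)c3ccc(C)cc3)c2c1 | intermediate
19 | 3-[2,3,5,6-tetramethoxy-4-(6-methoxy-1H-indol-3-yl)phenyl]-1H-indol-5-ol (CNP0234672.0, achiral) | COc1ccc2c(-c3c(OC)c(OC)c(-c4c[nH]c5ccc(O)cc45)c(OC)c3OC)c[nH]c2c1 | target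

**Step count**

Total step count: 9.
Longest linear sequence: 6 steps (steps 1, 3, 6, 7, 8, 9). The branch through steps 4 and 5 and the branch through steps 2 and 3 are of the same length.

**Steps most likely to fail**

**Step 8.**
- Process at risk: thermolysis of the Boc group may outrun the cycloaddition of the unactivated alkyne, after which the unprotected aminofuran would decompose. Ionisation of the electron-rich tertiary propargylic carbinol would be a second drain.
- Fallback: the second indole is brought in ready-made by known cross-coupling chemistry. It sets out from 2 and 11 and comes back to the route at 17.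
- Coupling of 11 with a threefold excess of 2 under the conditions of step 6 should give 3-(4-bromo-2,3,5,6-tetramethoxyphenyl)-6-methoxy-1-tosylindole F1, the surplus 2 being recovered.
- Commercial 5-benzyloxyindole is treated with Boc2O and DMAP in MeCN to give tert-butyl 5-(benzyloxy)indole-1-carboxylate F2.
- Iridium-catalysed C–H borylation ([Ir(OMe)(cod)]2, 4,4'-di-tert-butyl-2,2'-bipyridine, HBpin, THF, 60 °C), steered by the bulky carbamate away from C2 and C7 to C3, should give tert-butyl 5-(benzyloxy)-3-(4,4,5,5-tetramethyl-1,3,2-dioxaborolan-2-yl)indole-1-carboxylate F3.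
- Suzuki–Miyaura coupling of F1 with F3 gives tert-butyl 5-(benzyloxy)-3-[2,3,5,6-tetramethoxy-4-(6-methoxy-1-tosylindol-3-yl)phenyl]indole-1-carboxylate F4.
- Hydrogenolysis (H2, Pd/C, EtOAc/EtOH) frees the phenol and gives 17. Short heating in o-dichlorobenzene, or TFA in CH2Cl2, takes 17 on to 18.

**Step 7.**
- Process at risk: the acetylide may act as a base and enolise the hindered ketone, and the new tertiary alkoxide may attack the neighbouring Boc carbonyl.
- Fallback: the aryl–carbinol bond, not the alkynyl–carbinol bond, is made last. It sets out from 5 and 2 and comes back at 14.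
- Lithium (triisopropylsilyl)acetylide F5, made from the commercial alkyne and n-BuLi, is acylated by Weinreb amide 5 (THF, −78 °C). This gives tert-butyl N-(furan-2-yl)-N-[2-oxo-4-(triisopropylsilyl)but-3-yn-1-yl]carbamate F6.
- Aryllithium 6, generated from 2 as in step 3, should add at −78 °C to this unhindered and far more electrophilic ynone carbonyl, the bulky silyl group blocking conjugate addition.
- A cold quench gives racemic tert-butyl N-[2-(4-bromo-2,3,5,6-tetramethoxyphenyl)-2-hydroxy-4-(triisopropylsilyl)but-3-yn-1-yl]-N-(furan-2-yl)carbamate F7.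
- Coupling with 11 under the conditions of step 6 gives racemic tert-butyl N-(furan-2-yl)-N-{2-hydroxy-2-[2,3,5,6-tetramethoxy-4-(6-methoxy-1-tosylindol-3-yl)phenyl]-4-(triisopropylsilyl)but-3-yn-1-yl}carbamate F8.
- TBAF buffered with AcOH (THF, 0 °C) frees the alkyne terminus to give 14.

**Step 3.**
- Process at risk: the hindered aryllithium may take a proton from the methylene group of 5, which lies between amide and carbamate, instead of adding to the carbonyl. This merely quenches the organometallic.
- Fallback: the C–N bond is formed after the C–C bond. It sets out from 2, 4 and 3 and comes back at 7.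
- Aryllithium 6 is acylated by 4 itself (THF, −78 °C), a standard entry to α-chloro ketones, to give 1-(4-bromo-2,3,5,6-tetramethoxyphenyl)-2-chloroethan-1-one F9.
- The sodium salt of 3 (NaH, DMF, 0 °C, NaI cat.) is then alkylated with F9 to give 7.

**Further compounds**

F1 | step 8 | 3-(4-bromo-2,3,5,6-tetramethoxyphenyl)-6-methoxy-1-tosylindole | COc1ccc2c(-c3c(OC)c(OC)c(Br)c(OC)c3OC)cn(S(=O)(=O)c3ccc(C)cc3)c2c1
F2 | step 8 | tert-butyl 5-(benzyloxy)indole-1-carboxylate | CC(C)(C)OC(=O)n1ccc2cc(OCc3ccccc3)ccc21
F3 | step 8 | tert-butyl 5-(benzyloxy)-3-(4,4,5,5-tetramethyl-1,3,2-dioxaborolan-2-yl)indole-1-carboxylate | CC(C)(C)OC(=O)n1cc(B3OC(C)(C)C(C)(C)O3)c2cc(OCc3ccccc3)ccc21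
F4 | step 8 | tert-butyl 5-(benzyloxy)-3-[2,3,5,6-tetramethoxy-4-(6-methoxy-1-tosylindol-3-yl)phenyl]indole-1-carboxylate | CC(C)(C)OC(=O)n1cc(-c3c(OC)c(OC)c(-c4cn(S(=O)(=O)c5ccc(C)cc5)c5cc(OC)ccc45)c(OC)c3OC)c2cc(OCc3ccccc3)ccc21
F5 | step 7 | lithium (triisopropylsilyl)acetylide | [Li]C#C[Si](C(C)C)(C(C)C)C(C)C
F6 | step 7 | tert-butyl N-(furan-2-yl)-N-[2-oxo-4-(triisopropylsilyl)but-3-yn-1-yl]carbamate | CC(C)[Si](C#CC(=O)CN(C(=O)OC(C)(C)C)c1ccco1)(C(C)C)C(C)C
F7 | step 7 | racemic tert-butyl N-[2-(4-bromo-2,3,5,6-tetramethoxyphenyl)-2-hydroxy-4-(triisopropylsilyl)but-3-yn-1-yl]-N-(furan-2-yl)carbamate | CC(C)[Si](C#CC(O)(CN(C(=O)OC(C)(C)C)c1ccco1)c1c(OC)c(OC)c(Br)c(OC)c1OC)(C(C)C)C(C)C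
F8 | step 7 | racemic tert-butyl N-(furan-2-yl)-N-{2-hydroxy-2-[2,3,5,6-tetramethoxy-4-(6-methoxy-1-tosylindol-3-yl)phenyl]-4-(triisopropylsilyl)but-3-yn-1-yl}carbamate | CC(C)[Si](C#CC(O)(CN(C(=O)OC(C)(C)C)c1ccco1)c1c(OC)c(OC)c(-c2cn(S(=O)(=O)c3ccc(C)cc3)c3cc(OC)ccc23)c(OC)c1OC)(C(C)C)C(C)C
F9 | step 3 | 1-(4-bromo-2,3,5,6-tetramethoxyphenyl)-2-chloroethan-1-one | COc1c(Br)c(OC)c(OC)c(C(=O)CCl)c1OC
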